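**Retrosynthetic overview**
- Target 21 ⇐ acid 14: the C1'–C4' chain is grown from the CH2CO2H arm by reduction, methylenation, cross-metathesis with 2-methylbut-3-en-2-ol, hydrogenation and desilylation.
- 14 ⇐ anhydride 12: the C4–C4a bond is made by an enantioselective intramolecular nickel-catalysed reductive aryl–acyl coupling. This closes the pyranone ring (O1–C2–C3–C4–C4a–C8a), the only ring formed, onto the purchased benzene ring and sets C2.
- Feature used: the quaternary C2 carries two CH2 arms, C3 (in the pyranone ring) and C1' (side chain). C4 and C2' can therefore both be traced back to the two enantiotopic carbonyls of an achiral 3-aryloxy-3-methylglutaric anhydride.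
- 12 ⇐ diene 5: both allyl groups are cleaved to the diacid and dehydrated; the C4a iodide comes from a nitro group (reduction, Sandmeyer), so its position is fixed by the starting arene.
- 5 ⇐ 2 + 3: the O1–C8a bond is made by SNAr of the diallylmethylcarbinol alkoxide on an o-fluoronitroarene.

Key step: step 7

Assumptions: 2-bromo-4-fluoro-5-nitrophenol (1) is taken as a catalogue compound; the sense of induction of the chiral nickel catalyst in step 7 cannot be predicted, so the ligand antipode that delivers the (S)-acid 14 is to be selected.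

**Step 1**
Reactants: 1 2-bromo-4-fluoro-5-nitrophenol
Product: 2 (2-bromo-4-fluoro-5-nitrophenoxy)triisopropylsilane
Conditions: TIPSCl, imidazole, DMF, rt
Reagents that add atoms: triisopropylsilyl chloride, CC(C)[Si](Cl)(C(C)C)C(C)C
Why: Silyl ether formation on the acidic phenol with TIPSCl/imidazole is routine, and the bulky silyl group later shields the neighbouring C–Br bond.

**Step 2**
Reactants: 2 (2-bromo-4-fluoro-5-nitrophenoxy)triisopropylsilane; 3 4-methylhepta-1,6-dien-4-ol
Product: 5 [2-bromo-4-[(4-methylhepta-1,6-dien-4-yl)oxy]-5-nitrophenoxy]triisopropylsilane, via potassium 4-methylhepta-1,6-dien-4-olate 4 (not isolated)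
Conditions: 3 (1.2 equiv), KHMDS (1.1 equiv), THF, −78 °C; then 2, −78 → 0 °C
Reagents that add atoms: none
Why: Nucleophilic aromatic substitution (SNAr) through a Meisenheimer adduct: the fluoride ortho to the nitro group is displaced far faster than the bromide para to it, and at low temperature the hindered alkoxide should attack the activated carbon faster than the hindered silicon.

**Step 3**
Reactants: 5 [2-bromo-4-[(4-methylhepta-1,6-dien-4-yl)oxy]-5-nitrophenoxy]triisopropylsilane
Product: 8 3-[5-bromo-2-nitro-4-(triisopropylsilyloxy)phenoxy]-3-methylpentanedioic acid, via bis-ozonide 6 (not isolated), via dialdehyde 7 (not isolated)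
Conditions: O3, CH2Cl2, −78 °C; PPh3, −78 °C → rt; then NaClO2, NaH2PO4, 2-methyl-2-butene, t-BuOH/H2O, 0 °C → rt
Reagents that add atoms: ozone, [O-][O+]=O; sodium chlorite, [Na+].[O-]Cl=O
Why: Ozonolysis cleaves only the two terminal alkenes (the nitroarene is deactivated towards ozone), phosphine reduces the ozonide to the dialdehyde, and buffered Pinnick oxidation gives the diacid without the base that would trigger E1cB loss of the β-aryloxy group.

**Step 4**
Reactants: 8 3-[5-bromo-2-nitro-4-(triisopropylsilyloxy)phenoxy]-3-methylpentanedioic acid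
Product: 9 3-[2-amino-5-bromo-4-(triisopropylsilyloxy)phenoxy]-3-methylpentanedioic acid
Conditions: H2 (1 atm), 5% Pt/C (sulfided), EtOAc, rt
Reagents that add atoms: none
Why: Heterogeneous hydrogenation over sulfided platinum reduces the nitro group chemoselectively and is known to leave aryl bromides and silyl ethers untouched.

**Step 5**
Reactants: 9 3-[2-amino-5-bromo-4-(triisopropylsilyloxy)phenoxy]-3-methylpentanedioic acid
Product: 11 3-[5-bromo-2-iodo-4-(triisopropylsilyloxy)phenoxy]-3-methylpentanedioic acid, via arenediazonium tosylate 10 (not isolated)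
Conditions: NaNO2, p-TsOH·H2O, KI, MeCN/H2O, 10 °C → rt
Reagents that add atoms: potassium iodide, [K+].[I-]
Why: Sandmeyer-type iododediazoniation (diazotisation, then electron transfer from iodide) places the iodide exactly at the carbon ortho to the ether oxygen, the later C4a, with no regiochemical question.

**Step 6**
Reactants: 11 3-[5-bromo-2-iodo-4-(triisopropylsilyloxy)phenoxy]-3-methylpentanedioic acid
Product: 12 4-[5-bromo-2-iodo-4-(triisopropylsilyloxy)phenoxy]-4-methyloxane-2,6-dione
Conditions: Ac2O, 50 °C; volatiles removed in vacuo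
Reagents that add atoms: none
Why: Cyclodehydration of a 3,3-disubstituted glutaric acid with acetic anhydride is favoured by the gem-disubstituent effect, and the base-free medium leaves the β-aryloxy group in place; the product is achiral with two enantiotopic carbonyls.

**Step 7**
Reactants: 12 4-[5-bromo-2-iodo-4-(triisopropylsilyloxy)phenoxy]-4-methyloxane-2,6-dione
Product: 14 (S)-2-[7-bromo-2-methyl-4-oxo-6-(triisopropylsilyloxy)chroman-2-yl]acetic acid, via iodozinc carboxylate 13 (not isolated)
Conditions: NiBr2·glyme (10 mol %), i-Pr-BiOX (12 mol %, whichever antipode delivers (S)-14), Zn dust (2 equiv), DMA/THF (0.02 M), 0 °C → rt; then 1 M HCl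
Reagents that add atoms: none
Why: Proposed new method: Ni(0) carrying the chiral bioxazoline adds oxidatively to the C4a–I bond, the aryl–nickel species (after one-electron reduction by zinc) inserts into the acyl C–O bond of one of the two enantiotopic anhydride carbonyls, and C–C reductive elimination gives the C4 ketone and a zinc carboxylate while zinc returns nickel to Ni(0). The closest known reaction types are the nickel-catalysed reductive acylation of aryl halides by anhydrides and the nickel- or rhodium-catalysed enantioselective desymmetrisation of cyclic anhydrides with organozinc reagents; an intramolecular closure that selects between enantiotopic carbonyls has not been shown. The pyranone ring (O1–C2–C3–C4–C4a–C8a) closes by 6-exo-trig acyl substitution at the carbonyl that becomes C4. C2 is set by the ligand alone, because the ether tether holds both carbonyls at the same distance from nickel and only the chiral pocket decides which Ar–O rotamer delivers the aryl group. The step needs C–I over C–Br selectivity, which the faster oxidative addition of the iodide and the triisopropylsilyloxy group flanking the bromide should secure, and cyclisation over intermolecular acylation, which dilution and the gem-disubstituted tether should secure.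

**Step 8**
Reactants: 14 (S)-2-[7-bromo-2-methyl-4-oxo-6-(triisopropylsilyloxy)chroman-2-yl]acetic acid
Product: 15 (R)-7-bromo-2-(2-hydroxyethyl)-2-methyl-6-(triisopropylsilyloxy)chroman-4-one
Conditions: BH3·SMe2 (1.3 equiv), THF, 0 °C; MeOH quench
Reagents that add atoms: none
Why: Borane reduces the carboxylic acid through an acyloxyborane much faster than the electron-rich, cross-conjugated C4 aryl ketone (chemoselective borane reduction), and any C4 carbinol from over-reduction would be returned to the ketone in step 9.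

**Step 9**
Reactants: 15 (R)-7-bromo-2-(2-hydroxyethyl)-2-methyl-6-(triisopropylsilyloxy)chroman-4-one
Product: 16 (R)-2-[7-bromo-2-methyl-4-oxo-6-(triisopropylsilyloxy)chroman-2-yl]acetaldehyde
Conditions: Dess–Martin periodinane, NaHCO3, CH2Cl2, 0 °C → rt; used directly
Reagents that add atoms: none
Why: Dess–Martin oxidation under bicarbonate buffer gives the aldehyde without acid or base that could open the ring by retro-oxa-Michael (E1cB) loss of O1, so C2 is not touched.

**Step 10**
Reactants: 16 (R)-2-[7-bromo-2-methyl-4-oxo-6-(triisopropylsilyloxy)chroman-2-yl]acetaldehyde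
Product: 17 (R)-2-allyl-7-bromo-2-methyl-6-(triisopropylsilyloxy)chroman-4-one
Conditions: Ph3PCH3Br, KHMDS, THF, 0 °C; then 16 (ylide 1.1 equiv), −78 → −20 °C
Reagents that add atoms: methyltriphenylphosphonium bromide, C[P+](c1ccccc1)(c1ccccc1)c1ccccc1.[Br-]
Why: Wittig methylenation with one equivalent of salt-free ylide at low temperature: the aldehyde is far more electrophilic than the C4 ketone, and fast carbonyl addition should outrun enolisation, so C2 stays intact.

**Step 11**
Reactants: 17 (R)-2-allyl-7-bromo-2-methyl-6-(triisopropylsilyloxy)chroman-4-one; 18 2-methylbut-3-en-2-ol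
Product: 19 (R,E)-7-bromo-2-(4-hydroxy-4-methylpent-2-en-1-yl)-2-methyl-6-(triisopropylsilyloxy)chroman-4-one
Conditions: Hoveyda–Grubbs II (5 mol %), 18 (5 equiv), CH2Cl2, 40 °C
Reagents that add atoms: none
Why: Olefin cross-metathesis between the terminal allyl group and the slowly homodimerising tertiary allylic alcohol used in excess should give the E-disubstituted alkene with loss of ethene, while ketone, aryl bromide and silyl ether are inert to the ruthenium carbene.

**Step 12**
Reactants: 19 (R,E)-7-bromo-2-(4-hydroxy-4-methylpent-2-en-1-yl)-2-methyl-6-(triisopropylsilyloxy)chroman-4-one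
Product: 20 (R)-7-bromo-2-(4-hydroxy-4-methylpentyl)-2-methyl-6-(triisopropylsilyloxy)chroman-4-one
Conditions: H2 (1 atm), [Ir(cod)(PCy3)(py)]PF6 (5 mol %), CH2Cl2, rt
Reagents that add atoms: none
Why: Hydroxyl-directed homogeneous hydrogenation with Crabtree's catalyst saturates the disubstituted alkene without the hydrodebromination or ketone reduction expected from palladium on carbon.

**Step 13**
Reactants: 20 (R)-7-bromo-2-(4-hydroxy-4-methylpentyl)-2-methyl-6-(triisopropylsilyloxy)chroman-4-one
Product: 21 (R)-7-bromo-6-hydroxy-2-(4-hydroxy-4-methylpentyl)-2-methylchroman-4-one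
Conditions: TBAF (1.1 equiv), AcOH (1.2 equiv), THF, 0 °C
Reagents that add atoms: none
Why: Fluoride cleavage of the aryl silyl ether, buffered with acetic acid so that the chromanone is not exposed to basic fluoride or phenoxide that could racemise C2 by reversible retro-oxa-Michael ring opening.

**Compound list**
1 | 2-bromo-4-fluoro-5-nitrophenol | Oc1cc([N+](=O)[O-])c(F)cc1Br | starting material
2 | (2-bromo-4-fluoro-5-nitrophenoxy)triisopropylsilane | CC(C)[Si](Oc1cc([N+](=O)[O-])c(F)cc1Br)(C(C)C)C(C)C | intermediate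
3 | 4-methylhepta-1,6-dien-4-ol | C=CCC(C)(O)CC=C | starting material
4 | potassium 4-methylhepta-1,6-dien-4-olate | C=CCC(C)([O-])CC=C.[K+] | intermediate
5 | [2-bromo-4-[(4-methylhepta-1,6-dien-4-yl)oxy]-5-nitrophenoxy]triisopropylsilane | C=CCC(C)(CC=C)Oc1cc(Br)c(O[Si](C(C)C)(C(C)C)C(C)C)cc1[N+](=O)[O-] | intermediate
6 | bis-ozonide: [2-bromo-4-[[2-methyl-1,3-bis(1,2,4-trioxolan-3-yl)propan-2-yl]oxy]-5-nitrophenoxy]triisopropylsilane | CC(CC1OCOO1)(CC1OCOO1)Oc1cc(Br)c(O[Si](C(C)C)(C(C)C)C(C)C)cc1[N+](=O)[O-] | intermediate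
7 | 3-[5-bromo-2-nitro-4-(triisopropylsilyloxy)phenoxy]-3-methylpentanedial | CC(CC=O)(CC=O)Oc1cc(Br)c(O[Si](C(C)C)(C(C)C)C(C)C)cc1[N+](=O)[O-] | intermediate
8 | 3-[5-bromo-2-nitro-4-(triisopropylsilyloxy)phenoxy]-3-methylpentanedioic acid | CC(CC(=O)O)(CC(=O)O)Oc1cc(Br)c(O[Si](C(C)C)(C(C)C)C(C)C)cc1[N+](=O)[O-] | intermediate
9 | 3-[2-amino-5-bromo-4-(triisopropylsilyloxy)phenoxy]-3-methylpentanedioic acid | CC(CC(=O)O)(CC(=O)O)Oc1cc(Br)c(O[Si](C(C)C)(C(C)C)C(C)C)cc1N | intermediate
10 | 4-bromo-2-[(1,5-dihydroxy-3-methyl-1,5-dioxopentan-3-yl)oxy]-5-(triisopropylsilyloxy)benzenediazonium tosylate | CC(CC(=O)O)(CC(=O)O)Oc1cc(Br)c(O[Si](C(C)C)(C(C)C)C(C)C)cc1[N+]#N.Cc1ccc(S(=O)(=O)[O-])cc1 | intermediate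
11 | 3-[5-bromo-2-iodo-4-(triisopropylsilyloxy)phenoxy]-3-methylpentanedioic acid | CC(CC(=O)O)(CC(=O)O)Oc1cc(Br)c(O[Si](C(C)C)(C(C)C)C(C)C)cc1I | intermediate
12 | 4-[5-bromo-2-iodo-4-(triisopropylsilyloxy)phenoxy]-4-methyloxane-2,6-dione | CC1(Oc2cc(Br)c(O[Si](C(C)C)(C(C)C)C(C)C)cc2I)CC(=O)OC(=O)C1 | intermediate
13 | iodozinc (S)-2-[7-bromo-2-methyl-4-oxo-6-(triisopropylsilyloxy)chroman-2-yl]acetate | [Zn+2].[I-].[O-]C(=O)C[C@]1(C)CC(=O)c2cc(O[Si](C(C)C)(C(C)C)C(C)C)c(Br)cc2O1 | intermediate
14 | (S)-2-[7-bromo-2-methyl-4-oxo-6-(triisopropylsilyloxy)chroman-2-yl]acetic acid | OC(=O)C[C@]1(C)CC(=O)c2cc(O[Si](C(C)C)(C(C)C)C(C)C)c(Br)cc2O1 | intermediate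
15 | (R)-7-bromo-2-(2-hydroxyethyl)-2-methyl-6-(triisopropylsilyloxy)chroman-4-one | OCC[C@]1(C)CC(=O)c2cc(O[Si](C(C)C)(C(C)C)C(C)C)c(Br)cc2O1 | intermediate
16 | (R)-2-[7-bromo-2-methyl-4-oxo-6-(triisopropylsilyloxy)chroman-2-yl]acetaldehyde | O=CC[C@]1(C)CC(=O)c2cc(O[Si](C(C)C)(C(C)C)C(C)C)c(Br)cc2O1 | intermediate
17 | (R)-2-allyl-7-bromo-2-methyl-6-(triisopropylsilyloxy)chroman-4-one | C=CC[C@]1(C)CC(=O)c2cc(O[Si](C(C)C)(C(C)C)C(C)C)c(Br)cc2O1 | intermediate
18 | 2-methylbut-3-en-2-ol | C=CC(C)(C)O | starting material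
19 | (R,E)-7-bromo-2-(4-hydroxy-4-methylpent-2-en-1-yl)-2-methyl-6-(triisopropylsilyloxy)chroman-4-one | CC(C)(O)/C=C/C[C@]1(C)CC(=O)c2cc(O[Si](C(C)C)(C(C)C)C(C)C)c(Br)cc2O1 | intermediate
20 | (R)-7-bromo-2-(4-hydroxy-4-methylpentyl)-2-methyl-6-(triisopropylsilyloxy)chroman-4-one | CC(C)(O)CCC[C@]1(C)CC(=O)c2cc(O[Si](C(C)C)(C(C)C)C(C)C)c(Br)cc2O1 | intermediate
21 | (R)-7-bromo-6-hydroxy-2-(4-hydroxy-4-methylpentyl)-2-methylchroman-4-one | CC(C)(O)CCC[C@]1(C)CC(=O)c2cc(O)c(Br)cc2O1 | target

**Step count**
Total: 13 steps. Longest linear sequence: 13 steps (1 → 21).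

**Steps most likely to fail**

1. Step 7 (proposed new method). The ligand may discriminate poorly between the enantiotopic carbonyls. The aryl–nickel species may be protonated before acylation. Nickel may insert into the anhydride or into the C7–Br bond of the product. Fallback with known chemistry, from 12 back to 14: enantioselective methanolysis of 12 with a dimeric cinchona alkaloid catalyst ((DHQD)2AQN or its pseudo-enantiomer, MeOH, Et2O, −20 °C), the known alcoholytic desymmetrisation of prochiral glutaric anhydrides, should give (R)-3-[5-bromo-2-iodo-4-(triisopropylsilyloxy)phenoxy]-5-methoxy-3-methyl-5-oxopentanoic acid F1. Treatment with i-PrMgCl·LiCl (2.2 equiv, THF, −40 → 0 °C) then deprotonates the acid and exchanges iodine, not bromine, for magnesium. The aryl Grignard closes onto the ester arm (Parham-type cyclisation), the magnesium carboxylate arm being inert, and acidic work-up returns 14.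

2. Step 2. The silyl group may transfer from the electron-poor aryl silyl ether to the alkoxide, leaving an unreactive nitrophenoxide, or the hindered alkoxide may attack too slowly. Fallback, from 1 back to 5: the phenol is carried through the substitution as a base-stable ether and the silyl group is put on afterwards. PMBCl/K2CO3/DMF gives 1-bromo-5-fluoro-2-[(4-methoxybenzyl)oxy]-4-nitrobenzene F2. SNAr with alkoxide 4 gives 1-bromo-2-[(4-methoxybenzyl)oxy]-5-[(4-methylhepta-1,6-dien-4-yl)oxy]-4-nitrobenzene F3. DDQ (CH2Cl2/pH 7 buffer) frees 2-bromo-4-[(4-methylhepta-1,6-dien-4-yl)oxy]-5-nitrophenol F4, and TIPSCl/imidazole returns 5.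

3. Step 10. The basic ylide may enolise the β-aryloxy aldehyde and open the ring by E1cB loss of O1, which would erode C2 on reclosure, or it may also methylenate the C4 ketone. Fallback, from 15 back to 20, with no basic step and bypassing steps 9–12: Appel iodination (I2, PPh3, imidazole, CH2Cl2) gives (S)-7-bromo-2-(2-iodoethyl)-2-methyl-6-(triisopropylsilyloxy)chroman-4-one F5. Keck radical allylation with tributyl(2-methylallyl)stannane (AIBN, benzene, 80 °C) gives (R)-7-bromo-2-methyl-2-(4-methylpent-4-en-1-yl)-6-(triisopropylsilyloxy)chroman-4-one F6. Mukaiyama hydration (Co(acac)2, PhSiH3, O2, THF/i-PrOH) installs the tertiary hydroxyl with Markovnikov selectivity and gives 20.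

**Further compounds**
F1 | step 7 | (R)-3-[5-bromo-2-iodo-4-(triisopropylsilyloxy)phenoxy]-5-methoxy-3-methyl-5-oxopentanoic acid | OC(=O)C[C@](C)(CC(=O)OC)Oc1cc(Br)c(O[Si](C(C)C)(C(C)C)C(C)C)cc1I
F2 | step 2 | 1-bromo-5-fluoro-2-[(4-methoxybenzyl)oxy]-4-nitrobenzene | COc1ccc(COc2cc([N+](=O)[O-])c(F)cc2Br)cc1
F3 | step 2 | 1-bromo-2-[(4-methoxybenzyl)oxy]-5-[(4-methylhepta-1,6-dien-4-yl)oxy]-4-nitrobenzene | C=CCC(C)(CC=C)Oc1cc(Br)c(OCc2ccc(OC)cc2)cc1[N+](=O)[O-]
F4 | step 2 | 2-bromo-4-[(4-methylhepta-1,6-dien-4-yl)oxy]-5-nitrophenol | C=CCC(C)(CC=C)Oc1cc(Br)c(O)cc1[N+](=O)[O-]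
F5 | step 10 | (S)-7-bromo-2-(2-iodoethyl)-2-methyl-6-(triisopropylsilyloxy)chroman-4-one | ICC[C@]1(C)CC(=O)c2cc(O[Si](C(C)C)(C(C)C)C(C)C)c(Br)cc2O1
F6 | step 10 | (R)-7-bromo-2-methyl-2-(4-methylpent-4-en-1-yl)-6-(triisopropylsilyloxy)chroman-4-one | C=C(C)CCC[C@]1(C)CC(=O)c2cc(O[Si](C(C)C)(C(C)C)C(C)C)c(Br)cc2O1
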